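## Structural features

Sophonorol F is a 3-hydroxyisoflavanone: benzene ring A is fused through C4a and C8a to the dihydropyranone ring C (O1, C2, C3, C4), and benzene ring B is attached by C1' to C3. Ring A is a fully differentiated phloroglucinol, with a free hydroxyl at C5, a methyl ether at C7, the ring C oxygen O1 on C8a, a prenyl group at C8 and the C4 ketone on C4a; C6 is its only unsubstituted position. Ring B carries a methyl ether at C2', a prenyl group at C3' and a free hydroxyl at C4'. C3 is the only stereocentre, so no neighbouring centre can relay configuration; it is quaternary, bears OH, ring B, C2 and the C4 carbonyl, and is (S) (priorities OH > C4 > C2 > C1'). The fragile parts are the two trisubstituted prenyl olefins (acid closes them onto an ortho hydroxyl or adds across them; electrophilic halogen, peracids and osmium attack them first), the free phenols and the tertiary α-ketol. Because C3 has no hydrogen, it cannot epimerise by enolisation and ring C cannot open by β-elimination, so the centre can be installed early. The real difficulty is to make this oxygenated quaternary centre, flanked by a carbonyl and an ortho-substituted aryl group, as one enantiomer, and to place five different substituents on ring A without ambiguity. The plan exploits that O1 and the C4 carbonyl sit on neighbouring ring A carbons (C8a and C4a), and that the oxygen on C5, beside C4a, polarises a C4a–C8a aryne so that an oxygen nucleophile goes to C8a and the carbanion appears at C4a.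

## Logic of the disconnections

28 ⇒ 27. The three O–CH2 acetal bonds on O3, O5 and O4' are cut last. Free phenols and a free tertiary hydroxyl would be proton sources and competing nucleophiles in the ring-forming step, so they are masked until the end. A single acetal type keeps the endgame to one operation. The demand is an unmasking mild enough for two prenyl groups, one of them ortho to the phenol that is set free.

27 ⇒ 14 + 25 (stored as 23). O1–C8a and C4–C4a are cut together. This removes ring C in one stroke and divides the molecule into a ring A synthon with no stereochemistry and a C2–C3–C4 unit that already carries ring B and the finished stereocentre. The forward step must add the oxygen of 14 to C8a and not C4a, and must let the C4a carbanion reach the ester before it is protonated. It must do this without fragmenting the β-alkoxy ester.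

14 ⇒ 13 ⇒ 12. The O–Si bond on the primary oxygen and the O–CH2 acetal on the tertiary oxygen are protecting-group cuts. The tertiary oxygen needs a group that cannot migrate to the neighbouring primary alkoxide, which rules out silicon and acyl groups, and that can be put on without making an alkoxide. The primary oxygen needs a group that comes off under buffered, non-basic conditions.

12 ⇒ 3 + 11. The C3–C1' bond is cut. This separates ring B from a three-carbon keto ester and reduces the stereochemical problem to face selection at one ketone. The forward step must deliver a hindered, electron-rich aryl group to the Re face of 3 and must tolerate the prenyl olefin, which excludes osmium- or peracid-based ways of oxygenating C3.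

3 ⇒ 2 ⇒ 1. The C2 carbonyl is traced to a secondary alcohol and the silyl ether to a primary hydroxyl. Both steps are routine, and the stereocentre of 1 is irrelevant because it is oxidised away.

11 ⇒ 8 ⇒ 5 + 6; 5 ⇒ 4. The C–B bond is traced to C–Br, the C3'–CH2 bond of the prenyl group to a ring C–H flanked by two oxygens, and the acetal to the phenol. The bromine is already in place in 4, so no halogenation is ever run on a prenylated arene. The demand is a metalation of 5 that leaves the C–Br bond alone.

23 ⇒ 22 ⇒ 21. The O–S bond of the triflate and then the O–C(O)N bond are cut. This shows that the oxygen on C8a can serve first as a directing group and then as the leaving group. The hindered carbamate must be removed without acid, which would strip silicon from the electron-rich ring.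

21 ⇒ 19 + 6; 19 ⇒ 17. The C8–CH2 bond of the prenyl group and the C4a–Si bond are cut, in that order. Both positions are ortho to the carbamate oxygen and can be addressed one after the other by directed metalation. Silicon goes in first and prenyl last, so that no alkyllithium meets a benzylic–allylic methylene and no electrophilic halogen is needed on ring A. The first metalation must choose the carbamate/acetal position over the carbamate/methoxy position.

17 ⇒ 16 ⇒ 15. The carbamoyl and the acetal are removed to reach a symmetric, commercial diol. The price is one statistical mono-protection at the very start, on the cheapest material of the route.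

## Other disconnections considered

Alternative 1: Ring B is cut at C1'–C2' and C5'–C6'. In the forward step the bis(silyloxy)diene A1, with the prenyl group on its 2-position, adds to the terminal ynone A2 that is tethered to ring A through O1–C2. Loss of methoxide on fluoride work-up aromatises the adduct to the resorcinol ketone A3.
- In its favour: the ring B oxygen pattern and the prenyl position are fixed by the diene, and A1 derives from a simple prenylated acetoacetate. Cycloaddition–aromatisation of this kind is established chemistry, so on mechanism this alternative is the better-founded of the two. On certainty of the ring B prenyl position it is also the better, since no metalation of a bromoarene is needed.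
- Against it: A3 contains neither ring C nor the stereocentre. Its two phenols must be differentiated (4'-O protection, then methylation of the chelated 2'-OH), the acetal must be unmasked, and ring C must still be closed with control of C3. A2 is a base-sensitive α-aryloxy ynone.
- Comparison: it spends its key step on a ring that three routine steps from a commercial bromophenol already supply. On structure and step economy the chosen plan is clearly ahead.

Alternative 2: Ring A is cut at C5–C4a and C8–C8a. The silyloxydiene A4, with the prenyl group on its terminus, would add across the sulfonyl-bearing double bond of the enantiopure dihydropyranone A5. Loss of silyl methyl ether and benzenesulfinic acid would give A6 with C5–OH free.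
- In its favour: every ring A substituent is fixed by the diene, so there is no aryne regiochemistry, no directed-metalation regiochemistry and no statistical protection; on ring A regiocontrol it is the better plan. It also leaves one acetal fewer to remove, which is a small advantage.
- Equal point: like the chosen plan it carries a pre-formed quaternary centre through the ring-forming step.
- Against it: A5 is a vinylogous ester, an electron-rich dienophile activated only by the sulfonyl group. A4 is substituted at its nucleophilic terminus. The new bond to C4a forms next to the quaternary C3. Making A5 needs the same glycerate-type stereocentre plus the construction and sulfonylation of the pyranone, and the tertiary acetal problem of the endgame remains.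
- Comparison: it is weaker on reactivity match and on step economy.

Alternative 3: Ring C is cut at C3–C4. A chiral triazolium-derived carbene would turn the ring A aldehyde of the keto aldehyde A7 into an acyl anion equivalent that adds to the tethered ring B ketone, giving A8.
- In its favour: intramolecular crossed benzoin closure to 3-hydroxychroman-4-ones is an established, catalytic, enantioselective reaction class, so on precedent it is the better plan. The tertiary hydroxyl emerges unprotected, so only two phenolic acetals remain; on the endgame it is also the better. A7 comes from a simple phenol alkylation with an α-bromo ketone, so step count would be equal or slightly lower.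
- Against it: the acceptor is an ortho-methoxy, electron-rich aryl ketone, the least reactive class for this reaction. The aldehyde is flanked by two ortho oxygens. The α-aryloxy ketone can enolise and undergo aldol closure onto the aldehyde. Enantioselectivity would be set in the last C–C bond-forming step, on the full skeleton, with reversibility of the benzoin as a route to erosion.
- Comparison: the chosen plan fixes and can purify the stereocentre at fragment stage (12) and joins two finished halves. This decoupling of stereocontrol from ring closure is the reason for keeping it, at the price of a ring-forming step without direct precedent.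

Key step: step 15

Remarks on the chemistry (assumptions):
- The ligand antipode used in step 6 is the one that delivers the aryl group to the Re face of the ketone of 3.
- 5-Methoxyresorcinol and 4-bromo-3-methoxyphenol are taken as purchasable; they replace phloroglucinol and 4-bromoresorcinol and save the first differentiation of the oxygens on each ring.
- An atom-by-atom check shows that 14, 23, 27 and 28 share one constitution and the same (S) configuration at the carbon that becomes C3, so no structural correction is needed. The changes made concern how 23 is prepared (no halogenation of a prenylated phenol) and how the alkoxide is handled in step 15.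

## Route

Step 1
Reactants: 1 methyl 2,3-dihydroxypropanoate (racemic)
Product: 2 methyl 3-[(tert-butyldimethylsilyl)oxy]-2-hydroxypropanoate (racemic)
Conditions: TBSCl (1.05 equiv), imidazole, CH2Cl2, 0 °C
Reagents that add atoms: tert-butyldimethylsilyl chloride, CC(C)(C)[Si](C)(C)Cl
Why: Silyl ether formation; the primary hydroxyl reacts much faster than the secondary hydroxyl next to the ester, which is more hindered and less nucleophilic.

Step 2
Reactants: 2 methyl 3-[(tert-butyldimethylsilyl)oxy]-2-hydroxypropanoate
Product: 3 methyl 3-[(tert-butyldimethylsilyl)oxy]-2-oxopropanoate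
Conditions: Dess–Martin periodinane, CH2Cl2, 0 °C → rt
Reagents that add atoms: none
Why: Dess–Martin oxidation of the secondary α-hydroxy ester gives the α-keto ester under non-aqueous conditions that avoid hydrate formation and silyl loss; the stereocentre of 1 is erased here on purpose.

Step 3
Reactants: 4 4-bromo-3-methoxyphenol
Product: 5 1-bromo-2-methoxy-4-(methoxymethoxy)benzene
Conditions: MOMCl, i-Pr2NEt, CH2Cl2, 0 °C → rt
Reagents that add atoms: chloromethyl methyl ether, COCCl
Why: Williamson-type O-alkylation of the phenol; the acetal survives organolithium, fluoride and alkoxide chemistry and acidifies the ring hydrogen between the two oxygens.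

Step 4
Reactants: 5 1-bromo-2-methoxy-4-(methoxymethoxy)benzene; 6 prenyl bromide (1-bromo-3-methylbut-2-ene)
Product: 8 1-bromo-2-methoxy-4-(methoxymethoxy)-3-(3-methylbut-2-en-1-yl)benzene, via aryllithium 7 (not isolated)
Conditions: LiN(i-Pr)2, THF, −78 °C; CuBr·SMe2 (10 mol%), 6, −78 → 0 °C
Reagents that add atoms: none
Why: Directed ortho-lithiation with a lithium amide, which deprotonates the one hydrogen flanked by two oxygen substituents and does not exchange the bromine, followed by copper-catalysed SN2 allylation at the unsubstituted terminus of prenyl bromide. The lithium in 7 is meta to bromine, so it cannot eliminate to an aryne.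

Step 5
Reactants: 8 1-bromo-2-methoxy-4-(methoxymethoxy)-3-(3-methylbut-2-en-1-yl)benzene
Product: 11 [2-methoxy-4-(methoxymethoxy)-3-(3-methylbut-2-en-1-yl)phenyl]boronic acid, via aryllithium 9 (not isolated), via lithium triisopropoxyborate 10 (not isolated)
Conditions: n-BuLi, THF, −78 °C; B(O-i-Pr)3, −78 °C → rt; aq. NH4Cl
Reagents that add atoms: triisopropyl borate, CC(C)OB(OC(C)C)OC(C)C; water, O
Why: Bromine–lithium exchange at −78 °C is faster than any deprotonation of the prenyl methylene; borylation of the aryllithium and hydrolysis at about pH 6 give the boronic acid with both acetal and olefin intact.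

Step 6
Reactants: 3 methyl 3-[(tert-butyldimethylsilyl)oxy]-2-oxopropanoate; 11 [2-methoxy-4-(methoxymethoxy)-3-(3-methylbut-2-en-1-yl)phenyl]boronic acid
Product: 12 methyl (S)-3-[(tert-butyldimethylsilyl)oxy]-2-hydroxy-2-[2-methoxy-4-(methoxymethoxy)-3-(3-methylbut-2-en-1-yl)phenyl]propanoate
Conditions: [RhCl(C2H4)2]2 (2.5 mol%), 2,5-diphenylbicyclo[2.2.2]octa-2,5-diene (5.5 mol%; the enantiomer that gives (S)-12), KOH (10 mol%), 1,4-dioxane/H2O (10:1), 30 °C
Reagents that add atoms: none
Why: Rhodium-catalysed enantioselective 1,2-addition of an arylboronic acid to an α-keto ester: transmetalation gives an aryl–rhodium species (monovalent rhodium) that inserts the ester-activated ketone, and hydrolysis of the rhodium alkoxide turns the cycle over. The C3 stereocentre is set by the C2-symmetric diene, which must place the aryl group on the Re face of the ketone to give (S); the trisubstituted prenyl olefin is too hindered to compete for the metal.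

Step 7
Reactants: 12 methyl (S)-3-[(tert-butyldimethylsilyl)oxy]-2-hydroxy-2-[2-methoxy-4-(methoxymethoxy)-3-(3-methylbut-2-en-1-yl)phenyl]propanoate
Product: 13 methyl (S)-3-[(tert-butyldimethylsilyl)oxy]-2-(methoxymethoxy)-2-[2-methoxy-4-(methoxymethoxy)-3-(3-methylbut-2-en-1-yl)phenyl]propanoate
Conditions: MOMCl, i-Pr2NEt, n-Bu4NI (cat.), ClCH2CH2Cl, 60 °C
Reagents that add atoms: chloromethyl methyl ether, COCCl
Why: O-alkylation of the hindered tertiary α-hydroxy ester with the iodide-activated chloromethyl ether under amine base; no alkoxide is formed, so neither 1,4-silyl migration nor retro-aldol cleavage can occur, and an acetal cannot later migrate to the primary alkoxide as a silyl group would.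

Step 8
Reactants: 13 methyl (S)-3-[(tert-butyldimethylsilyl)oxy]-2-(methoxymethoxy)-2-[2-methoxy-4-(methoxymethoxy)-3-(3-methylbut-2-en-1-yl)phenyl]propanoate
Product: 14 methyl (S)-3-hydroxy-2-(methoxymethoxy)-2-[2-methoxy-4-(methoxymethoxy)-3-(3-methylbut-2-en-1-yl)phenyl]propanoate
Conditions: n-Bu4NF, AcOH, THF, 0 °C → rt
Reagents that add atoms: none
Why: Fluoride cleavage of the primary silyl ether, buffered with AcOH so that the liberated alkoxide is protonated before it can fragment or transesterify; acetals, ester and olefin are inert.

Step 9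
Reactants: 15 5-methoxyresorcinol (5-methoxybenzene-1,3-diol)
Product: 16 3-methoxy-5-(methoxymethoxy)phenol
Conditions: MOMCl (1.0 equiv), i-Pr2NEt, CH2Cl2, −10 °C → rt
Reagents that add atoms: chloromethyl methyl ether, COCCl
Why: Mono-O-alkylation of a symmetric diol with one equivalent of reagent; the outcome is statistical, and the bis-ether and recovered 15 are separated and recycled. This step decides which oxygen becomes O5.

Step 10
Reactants: 16 3-methoxy-5-(methoxymethoxy)phenol
Product: 17 3-methoxy-5-(methoxymethoxy)phenyl N,N-diethylcarbamate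
Conditions: NaH, THF, 0 °C; ClC(O)NEt2, rt
Reagents that add atoms: N,N-diethylcarbamoyl chloride, CCN(CC)C(Cl)=O
Why: O-carbamoylation of the sodium phenoxide; the diethylcarbamate is the strongest oxygen-based director for ortho-lithiation and needs no silyl triflate for its use, so the aryl acetal is not put at risk.

Step 11
Reactants: 17 3-methoxy-5-(methoxymethoxy)phenyl N,N-diethylcarbamate
Product: 19 5-methoxy-3-(methoxymethoxy)-2-(trimethylsilyl)phenyl N,N-diethylcarbamate, via aryllithium 18 (not isolated)
Conditions: s-BuLi, TMEDA, THF, −78 °C; Me3SiCl, −78 °C → rt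
Reagents that add atoms: chlorotrimethylsilane, C[Si](C)(C)Cl
Why: Directed ortho-metalation; lithiation should occur at the position flanked by the carbamate and the chelating acetal, the two strongest directors, not at the carbamate/methoxy or acetal/methoxy positions. Silylation at −78 °C precedes any anionic Fries shift.

Step 12
Reactants: 19 5-methoxy-3-(methoxymethoxy)-2-(trimethylsilyl)phenyl N,N-diethylcarbamate; 6 prenyl bromide
Product: 21 3-methoxy-5-(methoxymethoxy)-2-(3-methylbut-2-en-1-yl)-6-(trimethylsilyl)phenyl N,N-diethylcarbamate, via aryllithium 20 (not isolated)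
Conditions: s-BuLi, TMEDA, THF, −78 °C; CuBr·SMe2 (10 mol%), 6, −78 → −20 °C
Reagents that add atoms: none
Why: Second carbamate-directed ortho-lithiation at the only remaining ortho position, then copper-catalysed SN2 allylation. Because the prenyl group enters last, no alkyllithium meets a prenylated arene (no lateral lithiation) and no electrophilic halogen is used on ring A.

Step 13
Reactants: 21 3-methoxy-5-(methoxymethoxy)-2-(3-methylbut-2-en-1-yl)-6-(trimethylsilyl)phenyl N,N-diethylcarbamate
Product: 22 3-methoxy-5-(methoxymethoxy)-2-(3-methylbut-2-en-1-yl)-6-(trimethylsilyl)phenol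
Conditions: LiAlH4, THF, 0 → 50 °C; aq. KNaC4H4O6
Reagents that add atoms: none
Why: Reductive cleavage of the aryl carbamate: hydride attacks the carbamoyl carbon and releases the hindered phenoxide; acetal, aryl–silicon bond and olefin are inert, and the neutral tartrate work-up avoids protodesilylation of the electron-rich arylsilane.

Step 14
Reactants: 22 3-methoxy-5-(methoxymethoxy)-2-(3-methylbut-2-en-1-yl)-6-(trimethylsilyl)phenol
Product: 23 3-methoxy-5-(methoxymethoxy)-2-(3-methylbut-2-en-1-yl)-6-(trimethylsilyl)phenyl trifluoromethanesulfonate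
Conditions: NaH, THF, 0 °C; PhNTf2, rt
Reagents that add atoms: N-phenylbis(trifluoromethanesulfonimide), O=S(=O)(N(c1ccccc1)S(=O)(=O)C(F)(F)F)C(F)(F)F
Why: O-triflation of the hindered sodium phenoxide with a mild triflyl donor gives the 2-silylaryl triflate, the standard fluoride-triggered aryne precursor, without exposing olefin or acetal to triflic anhydride.

Step 15
Reactants: 14 methyl (S)-3-hydroxy-2-(methoxymethoxy)-2-[2-methoxy-4-(methoxymethoxy)-3-(3-methylbut-2-en-1-yl)phenyl]propanoate; 23 3-methoxy-5-(methoxymethoxy)-2-(3-methylbut-2-en-1-yl)-6-(trimethylsilyl)phenyl trifluoromethanesulfonate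
Product: 27 (S)-7-methoxy-3,5-bis(methoxymethoxy)-3-[2-methoxy-4-(methoxymethoxy)-3-(3-methylbut-2-en-1-yl)phenyl]-8-(3-methylbut-2-en-1-yl)chroman-4-one, via sodium alkoxide 24 (not isolated), via aryne 25 (not isolated), via aryl anion 26 (not isolated)
Conditions: NaH, THF, −20 °C; then 23 (1.5 equiv), CsF, 18-crown-6, THF, −20 °C → rt
Reagents that add atoms: none
Why: Proposed new method: fluoride attacks the silicon of 23 and triflate leaves to give aryne 25; the primary alkoxide 24 adds to the aryne carbon remote from the C5 acetal oxygen (future C8a), which places the carbanion of 26 on C4a, next to that oxygen and stabilised by its inductive pull; 26 then attacks the methyl ester through a six-membered transition state and the tetrahedral intermediate expels methoxide. The closest known reaction type is the aryne annulation of salicylate esters to xanthones, in which an oxygen nucleophile adds and the aryl anion is captured by the ester; here an aliphatic alkoxide and an aliphatic, α-alkoxy-activated ester take those roles. Ring C closes in the second event, by 6-exo-trig acyl substitution, after the intermolecular O1–C8a bond has formed. No stereocentre is created; C3 is quaternary, has no acidic hydrogen and none of its bonds is broken, so the configuration of 14 is carried into 27. The step needs oxygen to add at C8a in spite of the neighbouring prenyl group, which the distortion of the aryne by the C5 oxygen should secure. It also needs acyl capture to outrun protonation of 26, which the proton-free medium should secure (alkoxide preformed with NaH, hydrogen lost as gas, THF and not MeCN as solvent). The alkoxide is made cold and meets the aryne as it forms, to limit retro-aldol loss of formaldehyde and intermolecular transesterification.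

Step 16
Reactants: 27 (S)-7-methoxy-3,5-bis(methoxymethoxy)-3-[2-methoxy-4-(methoxymethoxy)-3-(3-methylbut-2-en-1-yl)phenyl]-8-(3-methylbut-2-en-1-yl)chroman-4-one
Product: 28 sophonorol F, (S)-3,5-dihydroxy-3-[4-hydroxy-2-methoxy-3-(3-methylbut-2-en-1-yl)phenyl]-7-methoxy-8-(3-methylbut-2-en-1-yl)chroman-4-one
Conditions: HCl (ca. 1 M), MeOH/H2O, 40 °C
Reagents that add atoms: none
Why: Acid-catalysed acetal exchange with methanol removes all three MOM groups. The C5 acetal is labilised by the peri carbonyl, the C4' acetal is an ordinary phenolic one, and the C3 acetal sits on an α-keto tertiary oxygen that is a good leaving alcohol; dilute acid at moderate temperature and controlled time should spare ortho-prenyl phenols.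

## Compound list

1 | methyl 2,3-dihydroxypropanoate (racemic) | COC(=O)C(O)CO | starting material
2 | methyl 3-[(tert-butyldimethylsilyl)oxy]-2-hydroxypropanoate (racemic) | COC(=O)C(O)CO[Si](C)(C)C(C)(C)C | intermediate
3 | methyl 3-[(tert-butyldimethylsilyl)oxy]-2-oxopropanoate | COC(=O)C(=O)CO[Si](C)(C)C(C)(C)C | intermediate
4 | 4-bromo-3-methoxyphenol | COc1cc(O)ccc1Br | starting material
5 | 1-bromo-2-methoxy-4-(methoxymethoxy)benzene | COCOc1ccc(Br)c(OC)c1 | intermediate
6 | prenyl bromide (1-bromo-3-methylbut-2-ene) | CC(C)=CCBr | starting material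
7 | [3-bromo-2-methoxy-6-(methoxymethoxy)phenyl]lithium | [Li]c1c(OCOC)ccc(Br)c1OC | intermediate
8 | 1-bromo-2-methoxy-4-(methoxymethoxy)-3-(3-methylbut-2-en-1-yl)benzene | COCOc1ccc(Br)c(OC)c1CC=C(C)C | intermediate
9 | [2-methoxy-4-(methoxymethoxy)-3-(3-methylbut-2-en-1-yl)phenyl]lithium | [Li]c1ccc(OCOC)c(CC=C(C)C)c1OC | intermediate
10 | lithium triisopropoxy[2-methoxy-4-(methoxymethoxy)-3-(3-methylbut-2-en-1-yl)phenyl]borate | [Li+].CC(C)O[B-](OC(C)C)(OC(C)C)c1ccc(OCOC)c(CC=C(C)C)c1OC | intermediate
11 | [2-methoxy-4-(methoxymethoxy)-3-(3-methylbut-2-en-1-yl)phenyl]boronic acid | COCOc1ccc(B(O)O)c(OC)c1CC=C(C)C | intermediate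
12 | methyl (S)-3-[(tert-butyldimethylsilyl)oxy]-2-hydroxy-2-[2-methoxy-4-(methoxymethoxy)-3-(3-methylbut-2-en-1-yl)phenyl]propanoate | CC(C)(C)[Si](C)(C)OC[C@@](O)(c1ccc(OCOC)c(CC=C(C)C)c1OC)C(=O)OC | intermediate
13 | methyl (S)-3-[(tert-butyldimethylsilyl)oxy]-2-(methoxymethoxy)-2-[2-methoxy-4-(methoxymethoxy)-3-(3-methylbut-2-en-1-yl)phenyl]propanoate | CC(C)(C)[Si](C)(C)OC[C@@](OCOC)(c1ccc(OCOC)c(CC=C(C)C)c1OC)C(=O)OC | intermediate
14 | methyl (S)-3-hydroxy-2-(methoxymethoxy)-2-[2-methoxy-4-(methoxymethoxy)-3-(3-methylbut-2-en-1-yl)phenyl]propanoate | OC[C@@](OCOC)(c1ccc(OCOC)c(CC=C(C)C)c1OC)C(=O)OC | intermediate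
15 | 5-methoxyresorcinol (5-methoxybenzene-1,3-diol) | COc1cc(O)cc(O)c1 | starting material
16 | 3-methoxy-5-(methoxymethoxy)phenol | COCOc1cc(O)cc(OC)c1 | intermediate
17 | 3-methoxy-5-(methoxymethoxy)phenyl N,N-diethylcarbamate | CCN(CC)C(=O)Oc1cc(OC)cc(OCOC)c1 | intermediate
18 | {2-[(diethylcarbamoyl)oxy]-4-methoxy-6-(methoxymethoxy)phenyl}lithium | CCN(CC)C(=O)Oc1cc(OC)cc(OCOC)c1[Li] | intermediate
19 | 5-methoxy-3-(methoxymethoxy)-2-(trimethylsilyl)phenyl N,N-diethylcarbamate | CCN(CC)C(=O)Oc1cc(OC)cc(OCOC)c1[Si](C)(C)C | intermediate
20 | {2-[(diethylcarbamoyl)oxy]-6-methoxy-4-(methoxymethoxy)-3-(trimethylsilyl)phenyl}lithium | CCN(CC)C(=O)Oc1c([Li])c(OC)cc(OCOC)c1[Si](C)(C)C | intermediate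
21 | 3-methoxy-5-(methoxymethoxy)-2-(3-methylbut-2-en-1-yl)-6-(trimethylsilyl)phenyl N,N-diethylcarbamate | CCN(CC)C(=O)Oc1c(CC=C(C)C)c(OC)cc(OCOC)c1[Si](C)(C)C | intermediate
22 | 3-methoxy-5-(methoxymethoxy)-2-(3-methylbut-2-en-1-yl)-6-(trimethylsilyl)phenol | COCOc1cc(OC)c(CC=C(C)C)c(O)c1[Si](C)(C)C | intermediate
23 | 3-methoxy-5-(methoxymethoxy)-2-(3-methylbut-2-en-1-yl)-6-(trimethylsilyl)phenyl trifluoromethanesulfonate | COCOc1cc(OC)c(CC=C(C)C)c(OS(=O)(=O)C(F)(F)F)c1[Si](C)(C)C | intermediate
24 | sodium alkoxide of 14 (sodium salt of the primary hydroxyl) | [Na+].[O-]C[C@@](OCOC)(c1ccc(OCOC)c(CC=C(C)C)c1OC)C(=O)OC | intermediate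
25 | 4-methoxy-6-(methoxymethoxy)-3-(3-methylbut-2-en-1-yl)-1,2-didehydrobenzene (ring A aryne) | COCOC1=CC(OC)=C(CC=C(C)C)C#C1 | intermediate
26 | sodium salt of the C4a carbanion of methyl (S)-3-[3-methoxy-5-(methoxymethoxy)-2-(3-methylbut-2-en-1-yl)phenoxy]-2-(methoxymethoxy)-2-[2-methoxy-4-(methoxymethoxy)-3-(3-methylbut-2-en-1-yl)phenyl]propanoate (carbanion on the ring carbon between the ether oxygen and the methoxymethoxy group) | [Na+].COCOc1cc(OC)c(CC=C(C)C)c(OC[C@@](OCOC)(c2ccc(OCOC)c(CC=C(C)C)c2OC)C(=O)OC)[c-]1 | intermediate
27 | (S)-7-methoxy-3,5-bis(methoxymethoxy)-3-[2-methoxy-4-(methoxymethoxy)-3-(3-methylbut-2-en-1-yl)phenyl]-8-(3-methylbut-2-en-1-yl)chroman-4-one (3,5,4'-tris-O-MOM sophonorol F) | COc1cc(OCOC)c2c(c1CC=C(C)C)OC[C@@](OCOC)(c1ccc(OCOC)c(CC=C(C)C)c1OC)C2=O | intermediate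
28 | sophonorol F, (S)-3,5-dihydroxy-3-[4-hydroxy-2-methoxy-3-(3-methylbut-2-en-1-yl)phenyl]-7-methoxy-8-(3-methylbut-2-en-1-yl)chroman-4-one | COc1cc(O)c2c(c1CC=C(C)C)OC[C@@](O)(c1ccc(O)c(CC=C(C)C)c1OC)C2=O | target

## Step count and least certain steps

Total: 16 steps. Longest linear sequence: 8 steps (steps 3–8, 15, 16 from 4; equally steps 9–14, 15, 16 from 15).

Step 15 (key step; it alone bears the label "Proposed new method:"). The most likely failure is that alkoxide 24 is lost before it meets the aryne, by retro-aldol release of formaldehyde or by attack on sulfur of the triflate, or that 26 is protonated before it reaches the ester, so that O-arylation stops at the open aryl ether. Crowding by the C8 prenyl group could also divert the oxygen to C4a.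

Fallback, by known chemistry, from 13 and 23 back to 27. The ester of 13 is saponified (LiOH, THF/MeOH/H2O) to (S)-3-[(tert-butyldimethylsilyl)oxy]-2-(methoxymethoxy)-2-[2-methoxy-4-(methoxymethoxy)-3-(3-methylbut-2-en-1-yl)phenyl]propanoic acid F1. Its carboxylate is combined with the aryne from 23 (CsF, THF, heat) in the known insertion of an aryne into the O–C(acyl) bond of a carboxylic acid (O-arylation, then acyl transfer to the neighbouring carbanion), giving the ortho-hydroxyaryl ketone (S)-3-[(tert-butyldimethylsilyl)oxy]-1-[2-hydroxy-4-methoxy-6-(methoxymethoxy)-3-(3-methylbut-2-en-1-yl)phenyl]-2-(methoxymethoxy)-2-[2-methoxy-4-(methoxymethoxy)-3-(3-methylbut-2-en-1-yl)phenyl]propan-1-one F2. A carboxylate is far less basic than 24 and cannot fragment. Buffered n-Bu4NF then frees the primary alcohol (S)-3-hydroxy-1-[2-hydroxy-4-methoxy-6-(methoxymethoxy)-3-(3-methylbut-2-en-1-yl)phenyl]-2-(methoxymethoxy)-2-[2-methoxy-4-(methoxymethoxy)-3-(3-methylbut-2-en-1-yl)phenyl]propan-1-one F3, and an intramolecular Mitsunobu etherification (PPh3, DIAD, THF) closes O1–C2 to give 27.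

Step 6. The hindered, electron-rich ortho-alkoxy aryl group may transfer slowly, so that protodeboronation and base-induced decomposition of the keto ester compete, and face discrimination between the CH2OSi and CO2Me arms of a small acyclic ketone may be poor.

Fallback from 8 and 3 back to 12. Aryllithium 9 (from 8, n-BuLi, −78 °C) is transmetalated with MgBr2·OEt2 and added to the ketone of 3 at −78 °C to give racemic methyl 3-[(tert-butyldimethylsilyl)oxy]-2-hydroxy-2-[2-methoxy-4-(methoxymethoxy)-3-(3-methylbut-2-en-1-yl)phenyl]propanoate F4. The enantiomers are separated by preparative chromatography on a chiral stationary phase; the (S)-enantiomer is 12 and methyl (R)-3-[(tert-butyldimethylsilyl)oxy]-2-hydroxy-2-[2-methoxy-4-(methoxymethoxy)-3-(3-methylbut-2-en-1-yl)phenyl]propanoate F5 is set aside.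

Step 16. Cleavage of the tertiary acetal may be incomplete at an acidity the prenyl groups tolerate; forcing it invites acid-catalysed closure of the C3' prenyl group onto the freed C4' hydroxyl and addition of HCl or methanol across the olefins.

Fallback from 12 back to 28, with a more labile group on O3. The tertiary alcohol 12 is protected with ethyl vinyl ether and pyridinium p-toluenesulfonate as methyl (2S)-3-[(tert-butyldimethylsilyl)oxy]-2-(1-ethoxyethoxy)-2-[2-methoxy-4-(methoxymethoxy)-3-(3-methylbut-2-en-1-yl)phenyl]propanoate F6 (both epimers at the acetal carbon). Buffered n-Bu4NF gives methyl (2S)-2-(1-ethoxyethoxy)-3-hydroxy-2-[2-methoxy-4-(methoxymethoxy)-3-(3-methylbut-2-en-1-yl)phenyl]propanoate F7. The annulation of step 15 with 23 gives (3S)-3-(1-ethoxyethoxy)-7-methoxy-5-(methoxymethoxy)-3-[2-methoxy-4-(methoxymethoxy)-3-(3-methylbut-2-en-1-yl)phenyl]-8-(3-methylbut-2-en-1-yl)chroman-4-one F8. Dilute HCl in MeOH at rt should then remove the 1-ethoxyethyl group within minutes and the two phenolic MOM groups under the mildest conditions used for prenylated phenols, giving 28.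

Step 11. Regiocontrol may be incomplete: metalation at the carbamate/methoxy position would exchange the places of silicon and prenyl on ring A.

Fallback from 15 back to 22, using symmetry in place of director ranking. Diol 15 is converted (NaH, ClC(O)NEt2) into 5-methoxy-1,3-phenylene bis(N,N-diethylcarbamate) F9, whose only doubly carbamate-flanked position is lithiated (s-BuLi, TMEDA, −78 °C) and silylated to 5-methoxy-2-(trimethylsilyl)-1,3-phenylene bis(N,N-diethylcarbamate) F10. The two remaining ring positions are equivalent, so a second lithiation with copper-catalysed prenylation gives 5-methoxy-4-(3-methylbut-2-en-1-yl)-2-(trimethylsilyl)-1,3-phenylene bis(N,N-diethylcarbamate) F11 without ambiguity. LiAlH4 frees 5-methoxy-4-(3-methylbut-2-en-1-yl)-2-(trimethylsilyl)benzene-1,3-diol F12, and MOMCl (1 equiv) with i-Pr2NEt should alkylate the less hindered hydroxyl (the one not flanked by the prenyl group) to give 22.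

## Further compounds

F1 | step 15 | (S)-3-[(tert-butyldimethylsilyl)oxy]-2-(methoxymethoxy)-2-[2-methoxy-4-(methoxymethoxy)-3-(3-methylbut-2-en-1-yl)phenyl]propanoic acid | CC(C)(C)[Si](C)(C)OC[C@@](OCOC)(c1ccc(OCOC)c(CC=C(C)C)c1OC)C(=O)O
F2 | step 15 | (S)-3-[(tert-butyldimethylsilyl)oxy]-1-[2-hydroxy-4-methoxy-6-(methoxymethoxy)-3-(3-methylbut-2-en-1-yl)phenyl]-2-(methoxymethoxy)-2-[2-methoxy-4-(methoxymethoxy)-3-(3-methylbut-2-en-1-yl)phenyl]propan-1-one | CC(C)(C)[Si](C)(C)OC[C@@](OCOC)(c1ccc(OCOC)c(CC=C(C)C)c1OC)C(=O)c1c(O)c(CC=C(C)C)c(OC)cc1OCOC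
F3 | step 15 | (S)-3-hydroxy-1-[2-hydroxy-4-methoxy-6-(methoxymethoxy)-3-(3-methylbut-2-en-1-yl)phenyl]-2-(methoxymethoxy)-2-[2-methoxy-4-(methoxymethoxy)-3-(3-methylbut-2-en-1-yl)phenyl]propan-1-one | OC[C@@](OCOC)(c1ccc(OCOC)c(CC=C(C)C)c1OC)C(=O)c1c(O)c(CC=C(C)C)c(OC)cc1OCOC
F4 | step 6 | methyl 3-[(tert-butyldimethylsilyl)oxy]-2-hydroxy-2-[2-methoxy-4-(methoxymethoxy)-3-(3-methylbut-2-en-1-yl)phenyl]propanoate (racemic) | CC(C)(C)[Si](C)(C)OCC(O)(c1ccc(OCOC)c(CC=C(C)C)c1OC)C(=O)OC
F5 | step 6 | methyl (R)-3-[(tert-butyldimethylsilyl)oxy]-2-hydroxy-2-[2-methoxy-4-(methoxymethoxy)-3-(3-methylbut-2-en-1-yl)phenyl]propanoate | CC(C)(C)[Si](C)(C)OC[C@](O)(c1ccc(OCOC)c(CC=C(C)C)c1OC)C(=O)OC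
F6 | step 16 | methyl (2S)-3-[(tert-butyldimethylsilyl)oxy]-2-(1-ethoxyethoxy)-2-[2-methoxy-4-(methoxymethoxy)-3-(3-methylbut-2-en-1-yl)phenyl]propanoate (both epimers at the acetal carbon) | CC(C)(C)[Si](C)(C)OC[C@@](OC(C)OCC)(c1ccc(OCOC)c(CC=C(C)C)c1OC)C(=O)OC
F7 | step 16 | methyl (2S)-2-(1-ethoxyethoxy)-3-hydroxy-2-[2-methoxy-4-(methoxymethoxy)-3-(3-methylbut-2-en-1-yl)phenyl]propanoate (both epimers at the acetal carbon) | OC[C@@](OC(C)OCC)(c1ccc(OCOC)c(CC=C(C)C)c1OC)C(=O)OC
F8 | step 16 | (3S)-3-(1-ethoxyethoxy)-7-methoxy-5-(methoxymethoxy)-3-[2-methoxy-4-(methoxymethoxy)-3-(3-methylbut-2-en-1-yl)phenyl]-8-(3-methylbut-2-en-1-yl)chroman-4-one (both epimers at the acetal carbon) | COc1cc(OCOC)c2c(c1CC=C(C)C)OC[C@@](OC(C)OCC)(c1ccc(OCOC)c(CC=C(C)C)c1OC)C2=O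
F9 | step 11 | 5-methoxy-1,3-phenylene bis(N,N-diethylcarbamate) | CCN(CC)C(=O)Oc1cc(OC)cc(OC(=O)N(CC)CC)c1
F10 | step 11 | 5-methoxy-2-(trimethylsilyl)-1,3-phenylene bis(N,N-diethylcarbamate) | CCN(CC)C(=O)Oc1cc(OC)cc(OC(=O)N(CC)CC)c1[Si](C)(C)C
F11 | step 11 | 5-methoxy-4-(3-methylbut-2-en-1-yl)-2-(trimethylsilyl)-1,3-phenylene bis(N,N-diethylcarbamate) | CCN(CC)C(=O)Oc1c(CC=C(C)C)c(OC)cc(OC(=O)N(CC)CC)c1[Si](C)(C)C
F12 | step 11 | 5-methoxy-4-(3-methylbut-2-en-1-yl)-2-(trimethylsilyl)benzene-1,3-diol | COc1cc(O)c([Si](C)(C)C)c(O)c1CC=C(C)C
A1 | alternative 1 | 1-methoxy-2-(3-methylbut-2-en-1-yl)-1,3-bis(trimethylsilyloxy)buta-1,3-diene | COC(O[Si](C)(C)C)=C(CC=C(C)C)C(=C)O[Si](C)(C)C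
A2 | alternative 1 | 1-[2-(dimethoxymethyl)-5-methoxy-3-(methoxymethoxy)-6-(3-methylbut-2-en-1-yl)phenoxy]but-3-yn-2-one | C#CC(=O)COc1c(C(OC)OC)c(OCOC)cc(OC)c1CC=C(C)C
A3 | alternative 1 | 1-[2,4-dihydroxy-3-(3-methylbut-2-en-1-yl)phenyl]-2-[2-(dimethoxymethyl)-5-methoxy-3-(methoxymethoxy)-6-(3-methylbut-2-en-1-yl)phenoxy]ethan-1-one | O=C(COc1c(C(OC)OC)c(OCOC)cc(OC)c1CC=C(C)C)c1ccc(O)c(CC=C(C)C)c1O
A4 | alternative 2 | 1,3-dimethoxy-7-methyl-1-(trimethylsilyloxy)octa-1,3,6-triene | COC(O[Si](C)(C)C)=CC(OC)=CCC=C(C)C
A5 | alternative 2 | (S)-3-(methoxymethoxy)-3-[2-methoxy-4-(methoxymethoxy)-3-(3-methylbut-2-en-1-yl)phenyl]-5-(phenylsulfonyl)-2,3-dihydro-4H-pyran-4-one | O=C1C(S(=O)(=O)c2ccccc2)=COC[C@@]1(OCOC)c1ccc(OCOC)c(CC=C(C)C)c1OC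
A6 | alternative 2 | 3,4'-bis-O-(methoxymethyl)sophonorol F | COc1cc(O)c2c(c1CC=C(C)C)OC[C@@](OCOC)(c1ccc(OCOC)c(CC=C(C)C)c1OC)C2=O
A7 | alternative 3 | 4-methoxy-6-(methoxymethoxy)-2-{2-[2-methoxy-4-(methoxymethoxy)-3-(3-methylbut-2-en-1-yl)phenyl]-2-oxoethoxy}-3-(3-methylbut-2-en-1-yl)benzaldehyde | O=Cc1c(OCOC)cc(OC)c(CC=C(C)C)c1OCC(=O)c1ccc(OCOC)c(CC=C(C)C)c1OC
A8 | alternative 3 | 5,4'-bis-O-(methoxymethyl)sophonorol F | COc1cc(OCOC)c2c(c1CC=C(C)C)OC[C@@](O)(c1ccc(OCOC)c(CC=C(C)C)c1OC)C2=O
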